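**Retrosynthetic overview**
1. Target 17 ⇒ ester C–O bond: cyclodecadienol 14 + 4-acetoxy-3-methoxybenzoic acid 15; 14 ⇒ 13 (isopropenyl → isopropyl).
2. The only ring ⇒ C1–C10 bond of 13, the bond made in the farnesyl → germacradienyl cyclisation (C1 electrophile, distal isoprene unit nucleophile): catalytic asymmetric intramolecular allylboration of the (2Z,6Z)-enal 11 carrying a (Z)-allyl boronate. This one step sets both stereocentres.
3. 11 ⇒ alcohol 10 ⇒ Ni-catalysed 1,4-hydroboration of the terminal 1,3-diene of tetraenol 8.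
4. 8 ⇒ C4–C5 bond: (Z)-dianion of prenol 6 + dienyl bromide 5; 5 ⇒ neryl acetate 1 by ene-chlorination and dehydrochlorination.
5. Ring order: one ring, closed in step 6; both Z ring alkenes are carried in from the nerol- and prenol-derived units.

Assumption: the target is taken exactly as written, i.e. both ring alkenes Z and (1R,10S), with the ester oxygen and the isopropyl group cis on the ring. The change of descriptor at C1 between 13 (1S) and 14 (1R) is a CIP priority change only, not an inversion.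

**Step 1**
Reactants: 1 neryl acetate
Product: 2 (2Z)-6-chloro-3,7-dimethylocta-2,7-dien-1-yl acetate (racemic at C6)
Conditions: Ca(OCl)2, CO2 (dry ice), CH2Cl2/H2O, 0 °C
Reagents that add atoms: calcium hypochlorite, [Ca+2].[O-]Cl.[O-]Cl
Why: HOCl formed in situ does an ene-type allylic chlorination (Cl to C6, alkene shifts to C7=C8) at the electron-rich terminal alkene, while the 2,3-alkene is deactivated by the allylic acetate; the racemic centre is destroyed in step 2.

**Step 2**
Reactants: 2 (2Z)-6-chloro-3,7-dimethylocta-2,7-dien-1-yl acetate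
Product: 4 (2Z,5E)-3,7-dimethylocta-2,5,7-trien-1-ol, via trienyl acetate 3 (not isolated)
Conditions: Li2CO3, LiBr, DMF, 100 °C; then K2CO3 (cat.), MeOH, rt
Reagents that add atoms: none
Why: E2 dehydrochlorination can only remove a C5–H and gives the conjugated (E)-diene under weakly basic conditions that do not move the skipped alkenes, and K2CO3/MeOH transesterification then frees the primary alcohol.

**Step 3**
Reactants: 4 (2Z,5E)-3,7-dimethylocta-2,5,7-trien-1-ol
Product: 5 (2Z,5E)-1-bromo-3,7-dimethylocta-2,5,7-triene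
Conditions: CBr4, PPh3, CH2Cl2, −30 → 0 °C; used crude
Reagents that add atoms: carbon tetrabromide, BrC(Br)(Br)Br
Why: The Appel reaction converts the primary allylic alcohol into the bromide under neutral, cold conditions that keep the 2Z geometry and leave the diene alone.

**Step 4**
Reactants: 5 (2Z,5E)-1-bromo-3,7-dimethylocta-2,5,7-triene; 6 prenol (3-methylbut-2-en-1-ol)
Product: 8 (2Z,6Z,9E)-3,7,11-trimethyldodeca-2,6,9,11-tetraen-1-ol, via dilithiated prenol 7 (not isolated)
Conditions: 6, n-BuLi (2.2 equiv), TMEDA, Et2O/hexane, 0 °C → rt; then 5, THF, −78 → 0 °C; H2O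
Reagents that add atoms: none
Why: Alkoxide-directed allylic lithiation of prenol deprotonates the methyl group cis to CH2OLi, and SN2 alkylation of this chelated dianion at its CH2Li terminus by the primary allylic bromide fixes the new 2Z alkene (dianion alkylation); the 6Z and 9E alkenes are not touched.

**Step 5**
Reactants: 8 (2Z,6Z,9E)-3,7,11-trimethyldodeca-2,6,9,11-tetraen-1-ol
Product: 10 (2Z,6Z,10Z)-3,7,11-trimethyl-12-(4,4,5,5-tetramethyl-1,3,2-dioxaborolan-2-yl)dodeca-2,6,10-trien-1-ol, via O-boryl ether 9 (not isolated)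
Conditions: HBpin (2.2 equiv), Ni(cod)2 (5 mol %), PCy3 (5 mol %), toluene, rt; then MeOH
Reagents that add atoms: pinacolborane, B1OC(C)(C)C(C)(C)O1
Why: Ni(0)/PCy3-catalysed 1,4-hydroboration goes through the s-cis diene, puts H on C9 and boron on the unsubstituted CH2 terminus and so gives the (Z)-allyl boronate (CH2B cis to the chain); the first equivalent of HBpin borylates the OH, which MeOH releases again.

**Step 6**
Reactants: 10 (2Z,6Z,10Z)-3,7,11-trimethyl-12-(4,4,5,5-tetramethyl-1,3,2-dioxaborolan-2-yl)dodeca-2,6,10-trien-1-ol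
Product: 13 (1S,2Z,6Z,10S)-3,7-dimethyl-10-(prop-1-en-2-yl)cyclodeca-2,6-dien-1-ol, via enal boronate 11 (not isolated), via cyclic borate ester 12 (not isolated)
Conditions: MnO2, toluene, 0 °C → rt, filter; filtrate added by syringe pump to (R)-TRIP (10 mol %), 4 Å MS, toluene, −30 °C, 2 mM; aq. NaHCO3
Reagents that add atoms: none
Why: Proposed new method: MnO2 oxidises only the allylic alcohol without Z→E drift, and the chiral phosphoric acid then activates the pinacol boronate by hydrogen bonding so that the tethered enal reacts through a closed six-membered chair in which C10 (the γ-carbon) attacks the Re face of C1 and the (Z)-boronate forces the chain axial, giving the 1,10-cis (1S,10S) ten-membered ring while high dilution suppresses oligomers; the closest known reactions are the chiral phosphoric acid-catalysed intermolecular allyl- and crotylboration of enals and the thermal intramolecular allylboration of (Z)-allyl boronates to cis-2-vinylcycloalkanols.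

**Step 7**
Reactants: 13 (1S,2Z,6Z,10S)-3,7-dimethyl-10-(prop-1-en-2-yl)cyclodeca-2,6-dien-1-ol
Product: 14 (1R,2Z,6Z,10S)-3,7-dimethyl-10-(propan-2-yl)cyclodeca-2,6-dien-1-ol
Conditions: H2 (1 atm), RhCl(PPh3)3 (5 mol %), benzene, rt
Reagents that add atoms: none
Why: Homogeneous hydrogenation with Wilkinson's catalyst reduces the unhindered 1,1-disubstituted isopropenyl alkene much faster than the two trisubstituted ring alkenes, and no stereocentre is formed or touched.

**Step 8**
Reactants: 14 (1R,2Z,6Z,10S)-3,7-dimethyl-10-(propan-2-yl)cyclodeca-2,6-dien-1-ol; 15 4-acetoxy-3-methoxybenzoic acid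
Product: 17 (1R,2Z,6Z,10S)-3,7-dimethyl-10-(propan-2-yl)cyclodeca-2,6-dien-1-yl 4-hydroxy-3-methoxybenzoate, via O-acetyl ester 16 (not isolated)
Conditions: 15, DCC, DMAP (cat.), CH2Cl2, 0 °C → rt; then pyrrolidine, rt
Reagents that add atoms: none
Why: Steglich esterification acylates the secondary allylic alcohol with retention at C1, and pyrrolidine aminolysis then removes the much more reactive aryl acetate while the hindered benzoate survives.

**Compound list**
1 | neryl acetate, (2Z)-3,7-dimethylocta-2,6-dien-1-yl acetate | CC(=O)OC/C=C(/C)CCC=C(C)C | starting material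
2 | (2Z)-6-chloro-3,7-dimethylocta-2,7-dien-1-yl acetate (racemic) | CC(=O)OC/C=C(/C)CCC(Cl)C(C)=C | intermediate
3 | (2Z,5E)-3,7-dimethylocta-2,5,7-trien-1-yl acetate | CC(=O)OC/C=C(/C)C/C=C/C(C)=C | intermediate (not isolated)
4 | (2Z,5E)-3,7-dimethylocta-2,5,7-trien-1-ol | OC/C=C(/C)C/C=C/C(C)=C | intermediate
5 | (2Z,5E)-1-bromo-3,7-dimethylocta-2,5,7-triene | BrC/C=C(/C)C/C=C/C(C)=C | intermediate
6 | prenol, 3-methylbut-2-en-1-ol | CC(C)=CCO | starting material
7 | dilithiated prenol, lithium (2Z)-4-lithio-3-methylbut-2-en-1-olate | [Li]C/C(C)=C\CO[Li] | intermediate (not isolated)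
8 | (2Z,6Z,9E)-3,7,11-trimethyldodeca-2,6,9,11-tetraen-1-ol | OC/C=C(/C)CC/C=C(/C)C/C=C/C(C)=C | intermediate
9 | 2-{[(2Z,6Z,10Z)-3,7,11-trimethyl-12-(4,4,5,5-tetramethyl-1,3,2-dioxaborolan-2-yl)dodeca-2,6,10-trien-1-yl]oxy}-4,4,5,5-tetramethyl-1,3,2-dioxaborolane | CC1(C)OB(OC/C=C(/C)CC/C=C(/C)CC/C=C(/C)CB2OC(C)(C)C(C)(C)O2)OC1(C)C | intermediate (not isolated)
10 | (2Z,6Z,10Z)-3,7,11-trimethyl-12-(4,4,5,5-tetramethyl-1,3,2-dioxaborolan-2-yl)dodeca-2,6,10-trien-1-ol | OC/C=C(/C)CC/C=C(/C)CC/C=C(/C)CB1OC(C)(C)C(C)(C)O1 | intermediate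
11 | (2Z,6Z,10Z)-3,7,11-trimethyl-12-(4,4,5,5-tetramethyl-1,3,2-dioxaborolan-2-yl)dodeca-2,6,10-trienal | O=C/C=C(/C)CC/C=C(/C)CC/C=C(/C)CB1OC(C)(C)C(C)(C)O1 | intermediate (not isolated)
12 | 2-{[(1S,2Z,6Z,10S)-3,7-dimethyl-10-(prop-1-en-2-yl)cyclodeca-2,6-dien-1-yl]oxy}-4,4,5,5-tetramethyl-1,3,2-dioxaborolane | CC1(C)OB(O[C@H]2/C=C(/C)CC/C=C(/C)CC[C@H]2C(C)=C)OC1(C)C | intermediate (not isolated)
13 | (1S,2Z,6Z,10S)-3,7-dimethyl-10-(prop-1-en-2-yl)cyclodeca-2,6-dien-1-ol | O[C@H]1/C=C(/C)CC/C=C(/C)CC[C@H]1C(C)=C | intermediate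
14 | (1R,2Z,6Z,10S)-3,7-dimethyl-10-(propan-2-yl)cyclodeca-2,6-dien-1-ol | O[C@H]1/C=C(/C)CC/C=C(/C)CC[C@H]1C(C)C | intermediate
15 | 4-acetoxy-3-methoxybenzoic acid | COc1cc(C(=O)O)ccc1OC(C)=O | starting material
16 | (1R,2Z,6Z,10S)-3,7-dimethyl-10-(propan-2-yl)cyclodeca-2,6-dien-1-yl 4-acetoxy-3-methoxybenzoate | COc1cc(C(=O)O[C@H]2/C=C(/C)CC/C=C(/C)CC[C@H]2C(C)C)ccc1OC(C)=O | intermediate (not isolated)
17 | (1R,2Z,6Z,10S)-3,7-dimethyl-10-(propan-2-yl)cyclodeca-2,6-dien-1-yl 4-hydroxy-3-methoxybenzoate | COc1cc(C(=O)O[C@H]2/C=C(/C)CC/C=C(/C)CC[C@H]2C(C)C)ccc1O | target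

**Step count**
Total steps: 8. Longest linear sequence: 8 (1 → 17); 6 and 15 are bought and enter in steps 4 and 8.

**Three steps most likely to fail**

Step 6 (ring closure). The ten-membered closure may lose to oligomerisation, or the macrocyclic transition state may not fit the catalyst pocket, giving low ee or the opposite facial sense (in which case (S)-TRIP is the first thing to try). The fallback keeps the same C1–C10 bond but makes it by umpolung allylchromium chemistry and corrects C1 during esterification; it sets out from 2 and comes back at 16. Methanolysis of 2 (K2CO3, MeOH) gives (2Z)-6-chloro-3,7-dimethylocta-2,7-dien-1-ol F1. Appel bromination gives (2Z)-1-bromo-6-chloro-3,7-dimethylocta-2,7-diene F2. Alkylation of dianion 7 at −78 °C, where the primary allylic bromide reacts and the secondary chloride is kept, gives (2Z,6Z)-10-chloro-3,7,11-trimethyldodeca-2,6,11-trien-1-ol F3. MnO2 gives (2Z,6Z)-10-chloro-3,7,11-trimethyldodeca-2,6,11-trienal F4. An intramolecular asymmetric Nozaki–Hiyama–Kishi allylation (CrCl2, NaI, chiral oxazoline–sulfonamide ligand, THF, high dilution) is anti-selective and should give the 1,10-trans alcohol (1R,2Z,6Z,10S)-3,7-dimethyl-10-(prop-1-en-2-yl)cyclodeca-2,6-dien-1-ol F5. Wilkinson hydrogenation gives (1S,2Z,6Z,10S)-3,7-dimethyl-10-(propan-2-yl)cyclodeca-2,6-dien-1-ol F6. Mitsunobu esterification with 15 (PPh3, DIAD) inverts C1 and gives 16, which is deacetylated as in step 8.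

Step 4 (dianion alkylation). The risks are attack through the internal carbon of the allyl dianion, SN2′ attack on 5, and base-induced 1,4-elimination of the doubly allylic bromide. The fallback builds the 2Z alkene by cuprate addition to an ynoate; it sets out from 5 and comes back at 8. Bromide 5 is alkylated with 3-lithio-1-(trimethylsilyl)propyne to give trimethyl[(5Z,8E)-6,10-dimethylundeca-5,8,10-trien-1-yn-1-yl]silane F7. MeLi·LiBr followed by ClCO2Me gives methyl (6Z,9E)-7,11-dimethyldodeca-6,9,11-trien-2-ynoate F8. Syn-addition of Me2CuLi at −78 °C gives methyl (2Z,6Z,9E)-3,7,11-trimethyldodeca-2,6,9,11-tetraenoate F9. DIBAL-H reduction then gives 8.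

Step 5 (1,4-hydroboration). The regiochemistry on a 1-alkyl-3-methyl diene (boron at the secondary terminus instead of the CH2) and the tolerance of the catalyst for the borylated allylic alcohol are uncertain. The fallback switches the allyl metal from boron to silicon; it sets out from 8 and comes back at 13. MnO2 oxidation of 8 gives (2Z,6Z,9E)-3,7,11-trimethyldodeca-2,6,9,11-tetraenal F10. Pd(PPh3)4-catalysed 1,4-hydrosilylation with HSiCl3, which places silicon on the CH2 next to the methyl-bearing carbon with Z geometry, gives (2Z,6Z,10Z)-3,7,11-trimethyl-12-(trichlorosilyl)dodeca-2,6,10-trienal F11, used without isolation. A chiral bisphosphoramide Lewis base (iPr2NEt, CH2Cl2, −78 °C, high dilution) then triggers the same closed-chair, syn-selective ring closure, and aqueous NaHCO3 work-up gives 13.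

**Further compounds**
F1 | step 6 | (2Z)-6-chloro-3,7-dimethylocta-2,7-dien-1-ol | OC/C=C(/C)CCC(Cl)C(C)=C
F2 | step 6 | (2Z)-1-bromo-6-chloro-3,7-dimethylocta-2,7-diene | BrC/C=C(/C)CCC(Cl)C(C)=C
F3 | step 6 | (2Z,6Z)-10-chloro-3,7,11-trimethyldodeca-2,6,11-trien-1-ol | OC/C=C(/C)CC/C=C(/C)CCC(Cl)C(C)=C
F4 | step 6 | (2Z,6Z)-10-chloro-3,7,11-trimethyldodeca-2,6,11-trienal | O=C/C=C(/C)CC/C=C(/C)CCC(Cl)C(C)=C
F5 | step 6 | (1R,2Z,6Z,10S)-3,7-dimethyl-10-(prop-1-en-2-yl)cyclodeca-2,6-dien-1-ol | O[C@@H]1/C=C(/C)CC/C=C(/C)CC[C@H]1C(C)=C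
F6 | step 6 | (1S,2Z,6Z,10S)-3,7-dimethyl-10-(propan-2-yl)cyclodeca-2,6-dien-1-ol | O[C@@H]1/C=C(/C)CC/C=C(/C)CC[C@H]1C(C)C
F7 | step 4 | trimethyl[(5Z,8E)-6,10-dimethylundeca-5,8,10-trien-1-yn-1-yl]silane | C[Si](C)(C)C#CCC/C=C(/C)C/C=C/C(C)=C
F8 | step 4 | methyl (6Z,9E)-7,11-dimethyldodeca-6,9,11-trien-2-ynoate | COC(=O)C#CCC/C=C(/C)C/C=C/C(C)=C
F9 | step 4 | methyl (2Z,6Z,9E)-3,7,11-trimethyldodeca-2,6,9,11-tetraenoate | COC(=O)/C=C(/C)CC/C=C(/C)C/C=C/C(C)=C
F10 | step 5 | (2Z,6Z,9E)-3,7,11-trimethyldodeca-2,6,9,11-tetraenal | O=C/C=C(/C)CC/C=C(/C)C/C=C/C(C)=C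
F11 | step 5 | (2Z,6Z,10Z)-3,7,11-trimethyl-12-(trichlorosilyl)dodeca-2,6,10-trienal | O=C/C=C(/C)CC/C=C(/C)CC/C=C(/C)C[Si](Cl)(Cl)Cl
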